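**Retrosynthetic overview**
1. Target 14 ⇐ C2‑O‑acetylation, C7‑O‑benzoylation, C7‑OH‑directed reduction of C2=O and desilylation ⇐ cyclohex‑4‑en‑2‑one 10. Numbering throughout: C1 = carbinol carbon carrying C7H2O, C2 = acetoxy carbon, C3 and C6 = benzoyloxy carbons, C4=C5 = alkene.
2. Key disconnection C1–C6: 10 ⇐ meso cyclopentene α‑ketol 9 by a chelation‑controlled, enantiotopic‑group‑selective α‑ketol (acyloin) 1,2‑shift. The five‑membered ring C2–C3–C4=C5–C6 is enlarged to the six‑membered ring by insertion of the exocyclic acyl carbon C1.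
3. Enabling feature: the tertiary carbinol C1 (OH + C7) sits next to an oxygenated C2, so the six‑ring hides an α‑ketol C1(OH)–C2(=O). Moving the C1–C6 bond back onto C2 gives a cyclopentene in which C3 and C6 (both cis‑OBz, flanking C4=C5) are mirror‑related, so the precursor is meso.
4. 9 ⇐ OsO4 α‑hydroxylation of the exocyclic silyl enol ether in 7 ⇐ singlet‑oxygen [4+2], peroxide reduction and benzoylation of 6‑siloxyfulvene 4 ⇐ C‑acylation/O‑silylation of sodium cyclopentadienide 1 with silyloxyacetate 2.
5. Ring order: the five‑membered carbocycle is bought as cyclopentadienide; the only ring construction is the five‑to‑six enlargement in step 5.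

Key step: step 5

Remark: the sense of induction of the chiral Cu(II) catalyst in step 5 cannot be assigned in advance; the ligand antipode that leads to 10 is assumed to be identified on first use.

Step 1
Reactants: 1 sodium cyclopentadienide; 2 methyl 2-[(tert-butyldimethylsilyl)oxy]acetate
Product: 4 6-(tert-butyldimethylsilyloxy)-6-[(tert-butyldimethylsilyloxy)methyl]fulvene, via sodium acylcyclopentadienide 3 (not isolated)
Conditions: THF, reflux; then TBSCl, −78 → 0 °C
Reagents that add atoms: tert-butyldimethylsilyl chloride, CC(C)(C)[Si](C)(C)Cl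
Why: Claisen-type C-acylation of cyclopentadienide by the ester gives the stabilised 6-oxidofulvene salt, whose hard oxygen is silylated (enolate O-silylation) to the 6-siloxyfulvene; no stereocentre is formed.

Step 2
Reactants: 4 6-(tert-butyldimethylsilyloxy)-6-[(tert-butyldimethylsilyloxy)methyl]fulvene
Product: 6 cis-5-[1,2-bis(tert-butyldimethylsilyloxy)ethylidene]cyclopent-2-ene-1,4-diol (racemic), via fulvene endoperoxide 5 (not isolated)
Conditions: O2, rose bengal (cat.), hν, CH2Cl2/MeOH, −78 °C; then thiourea, −78 °C → rt
Reagents that add atoms: dioxygen, O=O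
Why: Singlet oxygen should add [4+2] across the s-cis ring diene (as carbon dienophiles do with 6-acyloxyfulvenes) and thiourea reduces the O–O bond in situ, so both C–O bonds lie on one face (cis-diol); the product is racemic only because the exocyclic enol ether makes the two carbinol carbons different.

Step 3
Reactants: 6 cis-5-[1,2-bis(tert-butyldimethylsilyloxy)ethylidene]cyclopent-2-ene-1,4-diol
Product: 7 cis-5-[1,2-bis(tert-butyldimethylsilyloxy)ethylidene]cyclopent-2-ene-1,4-diyl dibenzoate (racemic)
Conditions: BzCl, pyridine, DMAP (cat.), CH2Cl2, 0 °C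
Reagents that add atoms: benzoyl chloride, O=C(Cl)c1ccccc1
Why: DMAP-catalysed acylation of two secondary allylic alcohols under basic conditions that spare the silyl enol ether; no stereocentre changes.

Step 4
Reactants: 7 cis-5-[1,2-bis(tert-butyldimethylsilyloxy)ethylidene]cyclopent-2-ene-1,4-diyl dibenzoate
Product: 9 meso-2-hydroxy-2-[(tert-butyldimethylsilyloxy)acetyl]cyclopent-4-ene-1,3-diyl dibenzoate (ring hydroxyl trans to both benzoates), via silyl hemiketal 8 (not isolated)
Conditions: OsO4 (2 mol %), NMO, acetone/H2O, 0 °C → rt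
Reagents that add atoms: osmium tetroxide, O=[Os](=O)(=O)=O; N-methylmorpholine N-oxide, C[N+]1([O-])CCOCC1
Why: Upjohn dihydroxylation of a silyl enol ether (α-hydroxylation): OsO4 should take the electron-rich exocyclic alkene rather than the ring alkene (deactivated by two allylic benzoates) from the face anti to both benzoates, so the new ring hydroxyl is trans to them, and the silyl hemiketal collapses to the ketone; both enantiomers of 7 converge on the same meso α-ketol.

Step 5
Reactants: 9 meso-2-hydroxy-2-[(tert-butyldimethylsilyloxy)acetyl]cyclopent-4-ene-1,3-diyl dibenzoate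
Product: 10 (1R,3R,6S)-1-hydroxy-2-oxo-1-[(tert-butyldimethylsilyloxy)methyl]cyclohex-4-ene-3,6-diyl dibenzoate
Conditions: Cu(OTf)2 (10 mol %), t-Bu-box (11 mol %, the antipode that leads to 10), 4 Å MS, CH2Cl2, 0 °C → rt
Reagents that add atoms: none
Why: Proposed new method: Cu(II) binds the tertiary hydroxyl and the exocyclic ketone of 9 as a five-membered chelate, and one allylic, benzoyloxy-bearing ring carbon (the future C6) shifts with retention from the carbinol carbon (C2) to the acyl carbon (C1), turning C2 into the ring ketone and C1 into the tertiary carbinol (α-ketol/acyloin rearrangement). The closest known reaction type is the Lewis-acid α-ketol ring enlargement of 1-acylcyclopentanols (D-homoannulation of 17-hydroxy-20-keto steroids) and its chiral-Lewis-acid-catalysed enantioselective version on 1-acylcycloalkanols; new here is the choice between two enantiotopic, oxygenated stereogenic ring carbons of a meso substrate. The six-membered ring is not closed by a cyclisation: it arises from the cyclopentene by ring enlargement, the exocyclic carbon C1 being inserted into the C2–C6 bond by the 1,2-shift. At C1 the chelate holds the carbonyl oxygen syn to the carbinol oxygen, so the migrating carbon bonds to the carbonyl face that leaves the new hydroxyl trans and the CH2OTBS group cis to the benzoates, while C3 and C6 keep their configuration and stay cis. The step needs enantiotopic-group selectivity and a chelated rather than open transition state: the C2-symmetric ligand should block one of the two mirror-related migration trajectories, and two-point binding enforces the syn geometry. The driving force is relief of the eclipsed, contiguously substituted cyclopentene in favour of the six-membered ring ketone.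

Step 6
Reactants: 10 (1R,3R,6S)-1-hydroxy-2-oxo-1-[(tert-butyldimethylsilyloxy)methyl]cyclohex-4-ene-3,6-diyl dibenzoate
Product: 11 (1R,3R,6S)-1-hydroxy-1-(hydroxymethyl)-2-oxocyclohex-4-ene-3,6-diyl dibenzoate
Conditions: HF·pyridine, THF/pyridine, 0 °C
Reagents that add atoms: none
Why: Fluoride cleavage of the primary silyl ether under buffered acidic conditions that should leave the benzoates, the tertiary α-ketol and the β,γ-unsaturated ketone untouched; no stereocentre changes.

Step 7
Reactants: 11 (1R,3R,6S)-1-hydroxy-1-(hydroxymethyl)-2-oxocyclohex-4-ene-3,6-diyl dibenzoate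
Product: 12 (1S,2S,3R,6S)-1,2-dihydroxy-1-(hydroxymethyl)cyclohex-4-ene-3,6-diyl dibenzoate (C1 geometry unchanged; descriptor changes by CIP priority only)
Conditions: Me4NBH(OAc)3, MeCN/AcOH, −30 °C
Reagents that add atoms: none
Why: Evans–Saksena directed reduction: the primary C7 hydroxyl exchanges onto boron and delivers hydride intramolecularly to C2 from the face that carries C7, which places the new C2 hydroxyl cis to the C1 hydroxyl and trans to the C3 benzoate.

Step 8
Reactants: 12 (1S,2S,3R,6S)-1,2-dihydroxy-1-(hydroxymethyl)cyclohex-4-ene-3,6-diyl dibenzoate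
Product: 13 (1S,2S,3R,6S)-1-(benzoyloxymethyl)-1,2-dihydroxycyclohex-4-ene-3,6-diyl dibenzoate
Conditions: BzCl (1.05 equiv), 2,4,6-collidine, CH2Cl2, −40 → 0 °C
Reagents that add atoms: benzoyl chloride, O=C(Cl)c1ccccc1
Why: Selective acylation of the primary alcohol over the flanked secondary and the tertiary alcohol at low temperature with one equivalent of acid chloride; no stereocentre changes.

Step 9
Reactants: 13 (1S,2S,3R,6S)-1-(benzoyloxymethyl)-1,2-dihydroxycyclohex-4-ene-3,6-diyl dibenzoate
Product: 14 (1R,2S,3R,6S)-2-acetoxy-1-(benzoyloxymethyl)-1-hydroxycyclohex-4-ene-3,6-diyl dibenzoate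
Conditions: Ac2O, pyridine, DMAP (cat.), 0 °C → rt
Reagents that add atoms: acetic anhydride, CC(=O)OC(C)=O
Why: DMAP-catalysed acetylation of the remaining secondary alcohol; the tertiary C1 hydroxyl should not react under these conditions; no stereocentre changes.

**Compound list**
1 | sodium cyclopentadienide | [Na+].[cH-]1cccc1 | starting material
2 | methyl 2-[(tert-butyldimethylsilyl)oxy]acetate | COC(=O)CO[Si](C)(C)C(C)(C)C | starting material
3 | sodium 2-(tert-butyldimethylsilyloxy)-1-(cyclopenta-2,4-dien-1-ylidene)ethanolate (sodium acylcyclopentadienide) | [Na+].[O-]C(CO[Si](C)(C)C(C)(C)C)=C1C=CC=C1 | intermediate (not isolated)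
4 | 6-(tert-butyldimethylsilyloxy)-6-[(tert-butyldimethylsilyloxy)methyl]fulvene | CC(C)(C)[Si](C)(C)OCC(O[Si](C)(C)C(C)(C)C)=C1C=CC=C1 | intermediate
5 | 7-[1,2-bis(tert-butyldimethylsilyloxy)ethylidene]-2,3-dioxabicyclo[2.2.1]hept-5-ene (racemic, one enantiomer drawn) | O1O[C@H]2C=C[C@@H]1/C2=C(/O[Si](C)(C)C(C)(C)C)CO[Si](C)(C)C(C)(C)C | intermediate (not isolated)
6 | cis-5-[1,2-bis(tert-butyldimethylsilyloxy)ethylidene]cyclopent-2-ene-1,4-diol (racemic, one enantiomer drawn) | O[C@H]1C=C[C@@H](O)/C1=C(/O[Si](C)(C)C(C)(C)C)CO[Si](C)(C)C(C)(C)C | intermediate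
7 | cis-5-[1,2-bis(tert-butyldimethylsilyloxy)ethylidene]cyclopent-2-ene-1,4-diyl dibenzoate (racemic, one enantiomer drawn) | O=C(c1ccccc1)O[C@H]1C=C[C@@H](OC(=O)c2ccccc2)/C1=C(/O[Si](C)(C)C(C)(C)C)CO[Si](C)(C)C(C)(C)C | intermediate
8 | silyl hemiketal: 2-hydroxy-2-[1-hydroxy-1,2-bis(tert-butyldimethylsilyloxy)ethyl]cyclopent-4-ene-1,3-diyl dibenzoate, ring OH trans to benzoates (racemic, one enantiomer drawn) | O=C(c1ccccc1)O[C@H]1C=C[C@@H](OC(=O)c2ccccc2)[C@@]1(O)[C@](O)(O[Si](C)(C)C(C)(C)C)CO[Si](C)(C)C(C)(C)C | intermediate (not isolated)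
9 | meso-2-hydroxy-2-[(tert-butyldimethylsilyloxy)acetyl]cyclopent-4-ene-1,3-diyl dibenzoate (benzoates cis to each other, ring OH trans to both) | O=C(c1ccccc1)O[C@H]1C=C[C@@H](OC(=O)c2ccccc2)[C@@]1(O)C(=O)CO[Si](C)(C)C(C)(C)C | intermediate
10 | (1R,3R,6S)-1-hydroxy-2-oxo-1-[(tert-butyldimethylsilyloxy)methyl]cyclohex-4-ene-3,6-diyl dibenzoate (C1–OH trans to both benzoates) | O=C1[C@H](OC(=O)c2ccccc2)C=C[C@H](OC(=O)c2ccccc2)[C@]1(O)CO[Si](C)(C)C(C)(C)C | intermediate
11 | (1R,3R,6S)-1-hydroxy-1-(hydroxymethyl)-2-oxocyclohex-4-ene-3,6-diyl dibenzoate | O=C1[C@H](OC(=O)c2ccccc2)C=C[C@H](OC(=O)c2ccccc2)[C@]1(O)CO | intermediate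
12 | (1S,2S,3R,6S)-1,2-dihydroxy-1-(hydroxymethyl)cyclohex-4-ene-3,6-diyl dibenzoate (C1–OH and C2–OH cis, both trans to the benzoates) | O[C@H]1[C@H](OC(=O)c2ccccc2)C=C[C@H](OC(=O)c2ccccc2)[C@]1(O)CO | intermediate
13 | (1S,2S,3R,6S)-1-(benzoyloxymethyl)-1,2-dihydroxycyclohex-4-ene-3,6-diyl dibenzoate | O[C@H]1[C@H](OC(=O)c2ccccc2)C=C[C@H](OC(=O)c2ccccc2)[C@]1(O)COC(=O)c1ccccc1 | intermediate
14 | (1R,2S,3R,6S)-2-acetoxy-1-(benzoyloxymethyl)-1-hydroxycyclohex-4-ene-3,6-diyl dibenzoate | CC(=O)O[C@H]1[C@H](OC(=O)c2ccccc2)C=C[C@H](OC(=O)c2ccccc2)[C@]1(O)COC(=O)c1ccccc1 | target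

Total step count: 9. Longest linear sequence: 9 steps (from 1 and 2).

**Steps most likely to fail**

Step 5 (proposed new method). The catalyst may not discriminate well between the two mirror-related migrating ring carbons (low enantiomeric purity), and part of the material may react through a non-chelated transition state that inverts C1. Fallback: setting out from 9, the same ring enlargement is run as the known, non-enantioselective Lewis-acid α-ketol rearrangement with an achiral chelating catalyst (Cu(OTf)2/2,2'-bipyridine, CH2Cl2). This should give the racemate, i.e. 10 together with its mirror image ent-10 F1, which is separated by preparative HPLC on a chiral stationary phase; the route is rejoined at 10.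

Step 2. The strained fulvene endoperoxide may rearrange by O–O homolysis before it is reduced, singlet oxygen may attack the electron-rich exocyclic enol ether instead of the ring diene, or the vinylogous silyl ester in 4 may be methanolysed. Fallback, which avoids a 6-siloxyfulvene altogether: setting out from 1, protonation with acetic acid gives cyclopenta-1,3-diene F2, which is condensed with (tert-butyldimethylsilyloxy)acetaldehyde under pyrrolidine catalysis in methanol to 6-[(tert-butyldimethylsilyloxy)methyl]fulvene F3. Photooxygenation with in situ thiourea reduction should pass through the endoperoxide F4 to the cis-diol F5, and benzoylation gives the dibenzoate F6. Ligand-accelerated OsO4 dihydroxylation (OsO4, NMO, quinuclidine) of the trisubstituted exocyclic alkene, anti to the benzoates, gives the tertiary/secondary diol F7, and Dess–Martin oxidation of its secondary carbinol rejoins the route at 9.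

Step 7. Hydride may be delivered from the wrong face, either by external attack on the less hindered face or by delivery from the tertiary C1 hydroxyl, giving the C2 epimer. Fallback: setting out from 11, an Evans–Tishchenko reduction with benzaldehyde (SmI2 pre-oxidised with PhCHO, THF, −10 °C) is used instead. The hemiacetal formed on the C7 oxygen transfers its hydride to C2 within a samarium chelate from the C7 face and leaves C7 as its benzoate, so reduction and C7 benzoylation occur together. No compound outside the list is made (none; F0), and the route is rejoined at 13.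

Further compounds
F1 | step 5 | ent-10, (1S,3S,6R)-1-hydroxy-2-oxo-1-[(tert-butyldimethylsilyloxy)methyl]cyclohex-4-ene-3,6-diyl dibenzoate | O=C1[C@@H](OC(=O)c2ccccc2)C=C[C@@H](OC(=O)c2ccccc2)[C@@]1(O)CO[Si](C)(C)C(C)(C)C
F2 | step 2 | cyclopenta-1,3-diene | C1C=CC=C1
F3 | step 2 | 6-[(tert-butyldimethylsilyloxy)methyl]fulvene | CC(C)(C)[Si](C)(C)OCC=C1C=CC=C1
F4 | step 2 | 7-[2-(tert-butyldimethylsilyloxy)ethylidene]-2,3-dioxabicyclo[2.2.1]hept-5-ene (racemic, one enantiomer drawn; not isolated) | O1O[C@H]2C=C[C@@H]1/C2=C/CO[Si](C)(C)C(C)(C)C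
F5 | step 2 | cis-5-[2-(tert-butyldimethylsilyloxy)ethylidene]cyclopent-2-ene-1,4-diol (racemic, one enantiomer drawn) | O[C@H]1C=C[C@@H](O)/C1=C/CO[Si](C)(C)C(C)(C)C
F6 | step 2 | cis-5-[2-(tert-butyldimethylsilyloxy)ethylidene]cyclopent-2-ene-1,4-diyl dibenzoate (racemic, one enantiomer drawn) | O=C(c1ccccc1)O[C@H]1C=C[C@@H](OC(=O)c2ccccc2)/C1=C/CO[Si](C)(C)C(C)(C)C
F7 | step 2 | 2-hydroxy-2-[1-hydroxy-2-(tert-butyldimethylsilyloxy)ethyl]cyclopent-4-ene-1,3-diyl dibenzoate, ring OH trans to benzoates (racemic, one enantiomer drawn) | O=C(c1ccccc1)O[C@H]1C=C[C@@H](OC(=O)c2ccccc2)[C@@]1(O)[C@H](O)CO[Si](C)(C)C(C)(C)C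
F0 | step 7 | none | none
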